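## The problem

Palstatin (21) is a flavonolignan: a 5,7-dihydroxyflavone whose ring B is fused through its 4'- and 5'-oxygens to a 1,4-dioxane. The dioxane carries a syringyl group on C-α and a hydroxymethyl group on C-β (C-3 and C-2 in benzodioxine numbering), and the 3'-methoxy group sits next to the oxygen that bears C-β. Three aryl units are therefore held by two kinds of link: the pyranone bridge C-2/C-3/C-4 between ring B and ring A, and the two aryl–O–C bonds of the dioxane, whose regiochemistry (which ring-B oxygen holds which carbon) must be fixed without ambiguity. The only stereocentres are the adjacent C-α and C-β, trans and (2R,3R). They are too far from the flavone to be steered by it, so they must be set together and early; once C-β is secure it anchors the absolute configuration, and C-α can at worst re-equilibrate towards the more stable trans ring. C-α is a benzylic ether on a 4-oxygenated aryl ring and can ionise under forcing acid. The phloroglucinol and syringyl phenols are oxidisable and carbon-nucleophilic, so they need masks that leave gently in the last step, and the finished pyranone should not meet strong nucleophiles or reducing metals. The enabling feature is in ring A: C-4a lies between two like oxygens (the future O-1 and the 5-OH) of a threefold-symmetric 1,3,5-trioxygenated ring. Ring C can thus be read as a ring-B aryl alkyne, one carbon monoxide and a 2-iodophloroglucinol triether, and whichever ortho oxygen closes the ring, the same flavone results.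

## Retrosynthesis

**21 to 20.** The O-1–C-2 bond of ring C and all five protecting groups are removed in thought, giving the fully masked ynone 20. Opening ring C at this bond, and not at C-2–C-1' or C-4–C-4a alone, leaves an acyclic precursor that one acid treatment can unmask and close. The forward step must cleave four aryl MOM ethers and one trityl ether and direct the freed ortho hydroxyl to the β-carbon of the ynone (6-endo) without disturbing C-α.

**20 to 16 + 19 (key cut).** The C-4–C-4a and C-3–C-4 bonds are cut together, so that C-4 comes from carbon monoxide, ring B arrives as terminal alkyne 16 and ring A as iodide 19. A cut at C-3–C-4 alone (acetylide plus aldehyde, then oxidation) needs an organolithium and two steps. A cut at C-2–C-1' needs a preformed 2-halochromone and a ring-B organometallic. The three-component cut joins two fragments of similar size under neutral conditions and puts every stereocentre in one fragment and none in the other. The forward reaction must insert CO before the alkyne is transferred; the doubly ortho-substituted, electron-rich iodide 19 is chosen for that.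

**19 to 18 to 17.** The C–I bond and the three MOM groups are removed, leading to phloroglucinol 17. Symmetry makes the iodination position unambiguous.

**16 to 15 to 14 to 13.** The terminal alkyne carbon is removed (aldehyde 15), and the aldehyde is traced through benzylic alcohol 14 to methyl ester 13. The ester is kept as the ring-B handle because it is inert to the boron aldol, borohydride and hot carbonate that build the dioxane.

**13 to 12.** The aryl C–O bond between the dioxane oxygen on C-α and ring B is cut, giving bromo alcohol 12. Cutting this aryl–oxygen bond, and not the alkyl C-α–O bond, means neither stereocentre is a reacting centre in the ring closure. The regiochemistry is already fixed because the other oxygen is the original phenol oxygen of 3. The forward step is an intramolecular Ullmann etherification that must prefer the six-membered ring; the trityl group on the primary oxygen ensures this.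

**12 to 11 to 10.** The trityl group is removed (diol 11) and the primary carbinol is traced to the imide carbonyl of aldol adduct 10. The reduction must spare the methyl benzoate.

**10 to 8 + 2.** The C-α–C-β bond is cut as an auxiliary-controlled syn aldol between aryloxyacetyl imide 8 and MOM-syringaldehyde 2. This single bond formation sets both stereocentres, absolute and relative, and no other cut in the dioxane offers that. The syn adduct maps onto the trans dioxane because ring closure retains configuration at both carbons.

**8 to 5 + 6; 5 to 4 to 3; 2 to 1.** The imide is cut at the N-acyl bond into acid 5 and (S)-4-benzyl-2-oxazolidinone 6. Acid 5 comes from bromophenol 3 by O-alkylation via tert-butyl ester 4, and 2 is the MOM ether of syringaldehyde 1.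

## Roads not taken

**Alternative 1:** The cut is the C-α–O bond to the 5'-oxygen of ring B. In the forward sense, Brønsted acid ionises either C-α epimer of glycerol aryl ether A1 to the para-quinone methide A2, which the neighbouring 5'-hydroxyl traps to give the trans benzodioxane aldehyde A3.
- Merits: only C-β has to be made enantiopure, C-α is corrected by thermodynamics, and no metal or protecting group is needed in the closure. In tolerance of stereochemical error at C-α this road is better than the chosen one.
- Weak points: the trans preference is an equilibrium position and not a kinetic certainty, so some cis isomer must be expected and removed. A1 still needs its own asymmetric entry to C-β and a regioselective etherification of a catechol-type ring. A3 has two free phenols and a primary alcohol that would intercept an aroylpalladium species, so they must be masked again before any carbonylative coupling. An electron-rich aldehyde under acid may also condense with itself.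
- Comparison: the chosen plan sets both centres kinetically by one auxiliary-controlled aldol and carries the protecting groups needed for the key step from the start. It pays with more steps to the dioxane.

**Alternative 2:** The cut is at C-4–C-4a and O-1–C-2, with ring A arriving as unprotected phloroglucinol 17. Heating β-keto ester A4 with 17 releases aroylketene A5, which C-acylates the phenol; cyclodehydration then gives the protected flavone A6.
- Merits: 17 needs no protection or halogenation, no palladium or CO is used, and A4 is about two steps from an ester such as 13. This road is several steps shorter, which the chosen plan cannot match.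
- Weak points: ketene release from a β-keto ester needs temperatures far above those of any other step, at which the benzylic C-α ether and the silyl ether are exposed. Phloroglucinol can also be O-acylated or acylated twice, and can give the isomeric 4-arylcoumarin by the Pechmann pathway if any acid is present. One partner must be used in excess.
- Comparison: the chosen plan forms the same C-4–C-4a bond at about 50 °C under neutral conditions, with chemoselectivity set by the catalytic cycle and not by a thermal balance.

**Alternative 3:** The cut is at both dioxane C–O bonds. With Cs2CO3, the phenoxide of fluorophenol A7 opens cis-epoxide A8 at the benzylic carbon with inversion, and the released alkoxide displaces the para-activated fluoride to give aldehyde A9.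
- Merits: two bonds and the ring form in one metal-free operation, the trans relationship follows stereospecifically from the cis epoxide, and A9 is one step from an alkyne. The benzodioxane is reached in fewer steps than here.
- Weak points: everything rests on A8, an electron-rich cis aryl epoxide that must be made in high enantiopurity from a (Z)-alkene, a substrate class where asymmetric epoxidation is less dependable. Such epoxides also open with partial cationic character, which erodes the inversion and gives cis/trans mixtures. The phenoxide must attack the epoxide and not another molecule's fluoride. A Smiles shift of the intermediate alkoxide could exchange the two oxygens.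
- Comparison: the chosen plan offers an aldol of established selectivity on this substrate type and a ring closure in which no stereocentre reacts. It has no step economy to set against Alternative 3.

Key step: step 14

Remark on the chemistry: the (2R,3R) descriptors of the dioxane correspond to the trans arrangement of aryl and hydroxymethyl groups. The primary alcohol is carried as a trityl ether, which cannot migrate under base and leaves under the same mild acid as the MOM ethers.

## Route

Step 1
Reactants: 1 syringaldehyde (4-hydroxy-3,5-dimethoxybenzaldehyde)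
Product: 2 3,5-dimethoxy-4-(methoxymethoxy)benzaldehyde
Conditions: MOMCl, iPr2NEt, CH2Cl2, 0 °C to rt
Reagents that add atoms: chloromethyl methyl ether, COCCl
Why: Williamson-type O-alkylation of the hindered phenol with the reactive α-chloro ether gives the MOM acetal, which masks the phenol through the aldol, hydride and base steps and leaves with acid at the end.

Step 2
Reactants: 3 methyl 3-bromo-4-hydroxy-5-methoxybenzoate
Product: 4 methyl 3-bromo-4-(2-tert-butoxy-2-oxoethoxy)-5-methoxybenzoate
Conditions: BrCH2CO2t-Bu, K2CO3, DMF, rt
Reagents that add atoms: tert-butyl bromoacetate, CC(C)(C)OC(=O)CBr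
Why: Phenoxide SN2 alkylation (Williamson ether synthesis) of an α-halo ester is fast even for a phenol flanked by Br and OMe; this step fixes which ring-B oxygen will carry C-β.

Step 3
Reactants: 4 methyl 3-bromo-4-(2-tert-butoxy-2-oxoethoxy)-5-methoxybenzoate
Product: 5 [2-bromo-6-methoxy-4-(methoxycarbonyl)phenoxy]acetic acid
Conditions: TFA, CH2Cl2, rt
Reagents that add atoms: none
Why: Acidolysis of the tert-butyl ester (loss of isobutene) frees the aliphatic acid, while the methyl benzoate, aryl bromide and aryl ether are inert to TFA.

Step 4
Reactants: 5 [2-bromo-6-methoxy-4-(methoxycarbonyl)phenoxy]acetic acid; 6 (S)-4-benzyl-2-oxazolidinone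
Product: 8 (4S)-4-benzyl-3-{[2-bromo-6-methoxy-4-(methoxycarbonyl)phenoxy]acetyl}-1,3-oxazolidin-2-one, via mixed pivalic anhydride 7 (not isolated)
Conditions: PivCl, Et3N, THF, −20 °C; then 6, LiCl, rt
Reagents that add atoms: none
Why: Mixed-anhydride N-acylation of the oxazolidinone under LiCl/Et3N; the nitrogen attacks the less hindered aryloxyacetyl carbonyl of 7 and the auxiliary stereocentre is not involved.

Step 5
Reactants: 8 (4S)-4-benzyl-3-{[2-bromo-6-methoxy-4-(methoxycarbonyl)phenoxy]acetyl}-1,3-oxazolidin-2-one; 2 3,5-dimethoxy-4-(methoxymethoxy)benzaldehyde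
Product: 10 (4S)-4-benzyl-3-{(2S,3R)-2-[2-bromo-6-methoxy-4-(methoxycarbonyl)phenoxy]-3-hydroxy-3-[3,5-dimethoxy-4-(methoxymethoxy)phenyl]propanoyl}-1,3-oxazolidin-2-one (syn aldol adduct), via dibutylboron Z-enolate 9 (not isolated)
Conditions: Bu2BOTf, Et3N, CH2Cl2, −78 to 0 °C; then 2, −78 to 0 °C; pH 7 buffer (NaH2PO4/Na2HPO4), MeOH, H2O2
Reagents that add atoms: none
Why: Evans syn aldol: Bu2BOTf/Et3N gives the Z-boron enolate 9, which reacts through a closed chair (Zimmerman–Traxler) transition state on the enolate face away from the benzyl group, setting C-β (2S in the adduct) and C-α (3R) syn, the pair that becomes the trans (2R,3R) dioxane; aryloxyacetyl imides with doubly ortho-substituted aryloxy groups are established substrates for this aldol.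

Step 6
Reactants: 10 syn aldol adduct
Product: 11 methyl 3-bromo-4-{[(1R,2R)-1,3-dihydroxy-1-[3,5-dimethoxy-4-(methoxymethoxy)phenyl]propan-2-yl]oxy}-5-methoxybenzoate
Conditions: NaBH4, THF/H2O, 0 °C to rt
Reagents that add atoms: none
Why: Borohydride reduction of the activated imide carbonyl (reductive auxiliary removal) proceeds in wet THF while the methyl benzoate and aryl bromide are untouched; neither stereocentre is enolisable in the product and the auxiliary is recovered.

Step 7
Reactants: 11 methyl 3-bromo-4-{[(1R,2R)-1,3-dihydroxy-1-[3,5-dimethoxy-4-(methoxymethoxy)phenyl]propan-2-yl]oxy}-5-methoxybenzoate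
Product: 12 methyl 3-bromo-4-{[(1R,2R)-1-hydroxy-1-[3,5-dimethoxy-4-(methoxymethoxy)phenyl]-3-(trityloxy)propan-2-yl]oxy}-5-methoxybenzoate
Conditions: TrCl, Et3N, DMAP (cat.), CH2Cl2, rt
Reagents that add atoms: trityl chloride, ClC(c1ccccc1)(c1ccccc1)c1ccccc1
Why: Tritylation through the trityl cation is selective for the primary hydroxyl over the hindered secondary benzylic one; the trityl ether cannot migrate to the neighbouring alkoxide in step 8 and is cleaved by the same acid as the MOM ethers.

Step 8
Reactants: 12 methyl 3-bromo-4-{[(1R,2R)-1-hydroxy-1-[3,5-dimethoxy-4-(methoxymethoxy)phenyl]-3-(trityloxy)propan-2-yl]oxy}-5-methoxybenzoate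
Product: 13 methyl (2R,3R)-3-[3,5-dimethoxy-4-(methoxymethoxy)phenyl]-8-methoxy-2-[(trityloxy)methyl]-2,3-dihydro-1,4-benzodioxine-6-carboxylate
Conditions: CuI (10 mol %), 3,4,7,8-tetramethyl-1,10-phenanthroline (20 mol %), Cs2CO3, toluene, 110 °C
Reagents that add atoms: none
Why: Intramolecular Ullmann-type C–O coupling: the caesium alkoxide of the benzylic alcohol replaces bromide at copper and closes the 1,4-dioxane in a 6-exo sense; only the aryl–O bond forms, so C-α and C-β keep their configuration and the syn adduct gives the trans (2R,3R) ring, while the blocked primary oxygen excludes a seven-membered ring.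

Step 9
Reactants: 13 methyl (2R,3R)-3-[3,5-dimethoxy-4-(methoxymethoxy)phenyl]-8-methoxy-2-[(trityloxy)methyl]-2,3-dihydro-1,4-benzodioxine-6-carboxylate
Product: 14 {(2R,3R)-3-[3,5-dimethoxy-4-(methoxymethoxy)phenyl]-8-methoxy-2-[(trityloxy)methyl]-2,3-dihydro-1,4-benzodioxin-6-yl}methanol
Conditions: i-Bu2AlH, CH2Cl2, −78 to 0 °C; aq. KNaC4H4O6
Reagents that add atoms: none
Why: Hydride reduction of the aryl ester to the benzylic alcohol; trityl, MOM and the ring ethers are stable to i-Bu2AlH.

Step 10
Reactants: 14 {(2R,3R)-3-[3,5-dimethoxy-4-(methoxymethoxy)phenyl]-8-methoxy-2-[(trityloxy)methyl]-2,3-dihydro-1,4-benzodioxin-6-yl}methanol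
Product: 15 (2R,3R)-3-[3,5-dimethoxy-4-(methoxymethoxy)phenyl]-8-methoxy-2-[(trityloxy)methyl]-2,3-dihydro-1,4-benzodioxine-6-carbaldehyde
Conditions: MnO2, CH2Cl2, rt
Reagents that add atoms: none
Why: MnO2 oxidises the primary benzylic alcohol selectively to the aldehyde without over-oxidation and without touching ethers or stereocentres.

Step 11
Reactants: 15 (2R,3R)-3-[3,5-dimethoxy-4-(methoxymethoxy)phenyl]-8-methoxy-2-[(trityloxy)methyl]-2,3-dihydro-1,4-benzodioxine-6-carbaldehyde
Product: 16 (2R,3R)-3-[3,5-dimethoxy-4-(methoxymethoxy)phenyl]-6-ethynyl-8-methoxy-2-[(trityloxy)methyl]-2,3-dihydro-1,4-benzodioxine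
Conditions: MeC(O)C(N2)P(O)(OMe)2, K2CO3, MeOH/THF, 0 °C to rt
Reagents that add atoms: dimethyl (1-diazo-2-oxopropyl)phosphonate, CC(=O)C(=[N+]=[N-])P(=O)(OC)OC
Why: Ohira–Bestmann (Seyferth–Gilbert) homologation: the diazomethylphosphonate anion formed by methanolysis adds to the non-enolisable aldehyde and the derived alkylidene carbene rearranges by 1,2-shift to the terminal alkyne; K2CO3/MeOH leaves both ether stereocentres alone.

Step 12
Reactants: 17 phloroglucinol (benzene-1,3,5-triol)
Product: 18 1,3,5-tris(methoxymethoxy)benzene
Conditions: NaH, MOMCl, DMF, 0 °C to rt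
Reagents that add atoms: chloromethyl methyl ether, COCCl
Why: Threefold Williamson-type O-alkylation of the phloroglucinol trianion; the hard, oxocarbenium-like electrophile favours oxygen over carbon.

Step 13
Reactants: 18 1,3,5-tris(methoxymethoxy)benzene
Product: 19 2-iodo-1,3,5-tris(methoxymethoxy)benzene
Conditions: NIS, DMF, 0 °C to rt, dark
Reagents that add atoms: N-iodosuccinimide, O=C1CCC(=O)N1I
Why: Electrophilic aromatic iodination; the three free ring positions are equivalent and strongly activated, so one equivalent of NIS under neutral conditions gives a single mono-iodide, after which the iodine deactivates and shields the ring against a second substitution.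

Step 14
Reactants: 16 (2R,3R)-3-[3,5-dimethoxy-4-(methoxymethoxy)phenyl]-6-ethynyl-8-methoxy-2-[(trityloxy)methyl]-2,3-dihydro-1,4-benzodioxine; 19 2-iodo-1,3,5-tris(methoxymethoxy)benzene
Product: 20 3-{(2R,3R)-3-[3,5-dimethoxy-4-(methoxymethoxy)phenyl]-8-methoxy-2-[(trityloxy)methyl]-2,3-dihydro-1,4-benzodioxin-6-yl}-1-[2,4,6-tris(methoxymethoxy)phenyl]prop-2-yn-1-one
Conditions: CO (5 bar), PdCl2(PPh3)2 (5 mol %), Et3N, THF, 50 °C
Reagents that add atoms: carbon monoxide, [C-]#[O+]
Why: Zerovalent palladium, formed in the flask from PdCl2(PPh3)2, adds oxidatively to the C–I bond of 19; CO binds and the aryl group migrates to it, giving a divalent aroylpalladium iodide and with it the C-4–C-4a bond. The alkyne of 16, deprotonated by Et3N at the metal, replaces iodide, and reductive elimination forms the C-3–C-4 bond and returns zerovalent palladium. The closest known reaction type is the copper-free carbonylative Sonogashira coupling of aryl iodides with aryl acetylenes to aryl ynones. No ring is closed and no stereocentre is created; C-α and C-β are spectators under neutral amine conditions at 50 °C. The selectivity needed is carbonylative over direct alkynylation. The two ortho methoxymethoxy groups of 19 slow transfer of the acetylide to the crowded arylpalladium species, and their electron release speeds aryl migration to CO; CO pressure and the absence of a copper acetylide push the same way. Leaving out copper and oxygen also limits dimerisation of 16, and 19 is used in slight excess. Because ring A is threefold symmetric, the new aroyl group has two equivalent ortho oxygens, so the later ring closure cannot give regioisomers.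

Step 15
Reactants: 20 3-{(2R,3R)-3-[3,5-dimethoxy-4-(methoxymethoxy)phenyl]-8-methoxy-2-[(trityloxy)methyl]-2,3-dihydro-1,4-benzodioxin-6-yl}-1-[2,4,6-tris(methoxymethoxy)phenyl]prop-2-yn-1-one
Product: 21 palstatin, 2-[(2R,3R)-3-(4-hydroxy-3,5-dimethoxyphenyl)-2-(hydroxymethyl)-8-methoxy-2,3-dihydro-1,4-benzodioxin-6-yl]-5,7-dihydroxy-4H-chromen-4-one
Conditions: HCl (2 M), MeOH/THF, 45 °C
Reagents that add atoms: none
Why: Acid-catalysed solvolysis removes the four MOM acetals and the trityl ether; the ortho hydroxyl freed next to the carbonyl then adds to the protonated ynone at its β-carbon (6-endo-dig oxa-Michael addition, the known acid-promoted cyclisation of ortho-alkynoylphenols) to form ring C, and any methanol or chloride adduct of the ynone converges on the same flavone by addition–elimination; C-β is inert and C-α, if it ionises, can only reclose, preferentially to the trans ring.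

## Compound list

1 | syringaldehyde (4-hydroxy-3,5-dimethoxybenzaldehyde) | COc1cc(C=O)cc(OC)c1O | starting material
2 | 3,5-dimethoxy-4-(methoxymethoxy)benzaldehyde | COCOc1c(OC)cc(C=O)cc1OC | intermediate
3 | methyl 3-bromo-4-hydroxy-5-methoxybenzoate | COC(=O)c1cc(Br)c(O)c(OC)c1 | starting material
4 | methyl 3-bromo-4-(2-tert-butoxy-2-oxoethoxy)-5-methoxybenzoate | COC(=O)c1cc(Br)c(OCC(=O)OC(C)(C)C)c(OC)c1 | intermediate
5 | [2-bromo-6-methoxy-4-(methoxycarbonyl)phenoxy]acetic acid | COC(=O)c1cc(Br)c(OCC(=O)O)c(OC)c1 | intermediate
6 | (S)-4-benzyl-2-oxazolidinone | O=C1N[C@@H](Cc2ccccc2)CO1 | starting material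
7 | [2-bromo-6-methoxy-4-(methoxycarbonyl)phenoxy]acetic pivalic anhydride | COC(=O)c1cc(Br)c(OCC(=O)OC(=O)C(C)(C)C)c(OC)c1 | intermediate (not isolated)
8 | (4S)-4-benzyl-3-{[2-bromo-6-methoxy-4-(methoxycarbonyl)phenoxy]acetyl}-1,3-oxazolidin-2-one | COC(=O)c1cc(Br)c(OCC(=O)N2C(=O)OC[C@@H]2Cc2ccccc2)c(OC)c1 | intermediate
9 | dibutylboron (Z)-enolate of 8 | CCCCB(CCCC)O/C(=C\Oc1c(Br)cc(C(=O)OC)cc1OC)N1C(=O)OC[C@@H]1Cc1ccccc1 | intermediate (not isolated)
10 | (4S)-4-benzyl-3-{(2S,3R)-2-[2-bromo-6-methoxy-4-(methoxycarbonyl)phenoxy]-3-hydroxy-3-[3,5-dimethoxy-4-(methoxymethoxy)phenyl]propanoyl}-1,3-oxazolidin-2-one | COCOc1c(OC)cc([C@@H](O)[C@H](Oc2c(Br)cc(C(=O)OC)cc2OC)C(=O)N2C(=O)OC[C@@H]2Cc2ccccc2)cc1OC | intermediate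
11 | methyl 3-bromo-4-{[(1R,2R)-1,3-dihydroxy-1-[3,5-dimethoxy-4-(methoxymethoxy)phenyl]propan-2-yl]oxy}-5-methoxybenzoate | COCOc1c(OC)cc([C@@H](O)[C@H](Oc2c(Br)cc(C(=O)OC)cc2OC)CO)cc1OC | intermediate
12 | methyl 3-bromo-4-{[(1R,2R)-1-hydroxy-1-[3,5-dimethoxy-4-(methoxymethoxy)phenyl]-3-(trityloxy)propan-2-yl]oxy}-5-methoxybenzoate | COCOc1c(OC)cc([C@@H](O)[C@H](Oc2c(Br)cc(C(=O)OC)cc2OC)COC(c2ccccc2)(c2ccccc2)c2ccccc2)cc1OC | intermediate
13 | methyl (2R,3R)-3-[3,5-dimethoxy-4-(methoxymethoxy)phenyl]-8-methoxy-2-[(trityloxy)methyl]-2,3-dihydro-1,4-benzodioxine-6-carboxylate | COCOc1c(OC)cc([C@H]2Oc3cc(C(=O)OC)cc(OC)c3O[C@@H]2COC(c4ccccc4)(c4ccccc4)c4ccccc4)cc1OC | intermediate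
14 | {(2R,3R)-3-[3,5-dimethoxy-4-(methoxymethoxy)phenyl]-8-methoxy-2-[(trityloxy)methyl]-2,3-dihydro-1,4-benzodioxin-6-yl}methanol | COCOc1c(OC)cc([C@H]2Oc3cc(CO)cc(OC)c3O[C@@H]2COC(c4ccccc4)(c4ccccc4)c4ccccc4)cc1OC | intermediate
15 | (2R,3R)-3-[3,5-dimethoxy-4-(methoxymethoxy)phenyl]-8-methoxy-2-[(trityloxy)methyl]-2,3-dihydro-1,4-benzodioxine-6-carbaldehyde | COCOc1c(OC)cc([C@H]2Oc3cc(C=O)cc(OC)c3O[C@@H]2COC(c4ccccc4)(c4ccccc4)c4ccccc4)cc1OC | intermediate
16 | (2R,3R)-3-[3,5-dimethoxy-4-(methoxymethoxy)phenyl]-6-ethynyl-8-methoxy-2-[(trityloxy)methyl]-2,3-dihydro-1,4-benzodioxine | COCOc1c(OC)cc([C@H]2Oc3cc(C#C)cc(OC)c3O[C@@H]2COC(c4ccccc4)(c4ccccc4)c4ccccc4)cc1OC | intermediate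
17 | phloroglucinol (benzene-1,3,5-triol) | Oc1cc(O)cc(O)c1 | starting material
18 | 1,3,5-tris(methoxymethoxy)benzene | COCOc1cc(OCOC)cc(OCOC)c1 | intermediate
19 | 2-iodo-1,3,5-tris(methoxymethoxy)benzene | COCOc1cc(OCOC)c(I)c(OCOC)c1 | intermediate
20 | 3-{(2R,3R)-3-[3,5-dimethoxy-4-(methoxymethoxy)phenyl]-8-methoxy-2-[(trityloxy)methyl]-2,3-dihydro-1,4-benzodioxin-6-yl}-1-[2,4,6-tris(methoxymethoxy)phenyl]prop-2-yn-1-one | COCOc1c(OC)cc([C@H]2Oc3cc(C#CC(=O)c4c(OCOC)cc(OCOC)cc4OCOC)cc(OC)c3O[C@@H]2COC(c5ccccc5)(c5ccccc5)c5ccccc5)cc1OC | intermediate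
21 | palstatin, 2-[(2R,3R)-3-(4-hydroxy-3,5-dimethoxyphenyl)-2-(hydroxymethyl)-8-methoxy-2,3-dihydro-1,4-benzodioxin-6-yl]-5,7-dihydroxy-4H-chromen-4-one | COc1cc([C@H]2Oc3cc(-c4cc(=O)c5c(O)cc(O)cc5o4)cc(OC)c3O[C@@H]2CO)cc(OC)c1O | target

## Step count and risks

Total step count: 15. Longest linear sequence: 12 steps (steps 2 to 11, then 14 and 15, from 3).

**Step 14 (key step).** The palladium cycle may bypass CO and transfer the acetylide directly to the arylpalladium species (plain Sonogashira coupling to the diarylalkyne). It may also stall at oxidative addition into the crowded, electron-rich C–I bond, leaving 16 to dimerise. Both follow from asking an electron-rich iodide to react quickly while CO, a good ligand, occupies the metal.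
Fallback: give up the three-component coupling and join the same fragments by addition and oxidation. Starting from 18, n-BuLi (THF, 0 °C) removes the proton between two methoxymethoxy groups to give 2-lithio-1,3,5-tris(methoxymethoxy)benzene F1, and DMF converts it into 2,4,6-tris(methoxymethoxy)benzaldehyde F2. Alkyne 16 is deprotonated with n-BuLi (THF, −78 °C) to its lithium acetylide F3, which adds to F2 to give propargylic alcohol F4 as both carbinol epimers. MnO2 in CH2Cl2 oxidises F4 and the route is rejoined at 20.

**Step 8.** Ring closure may be slow, because a hindered secondary benzylic alkoxide must couple at an ortho-alkoxy aryl bromide. At 110 °C with carbonate this leaves room for protodebromination and for a base-induced Smiles-type shift of the ester-activated aryl group from one oxygen to the other, which would exchange the positions of the two dioxane substituents.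
Fallback: reverse the polarity of the aryl partner so that no hot base is needed. Starting from 12, Miyaura borylation (B2pin2, Pd(dppf)Cl2, KOAc, dioxane, 80 °C) gives the pinacol arylboronate F5. Oxidative Chan–Lam-type etherification with divalent copper (Cu(OAc)2, pyridine, 4 Å molecular sieves, air, CH2Cl2, rt) then closes the six-membered ring on the benzylic hydroxyl, again without touching either stereocentre, and the route is rejoined at 13.

**Step 15.** Unmasking and ring closure are asked of one acid treatment. If an ortho MOM group is lost while ynone is still present under only weakly acidic local conditions, the phenol may close in the 5-exo sense to the aurone skeleton, or partly unmasked species may accumulate. Acid strong enough for the last MOM ethers may also reversibly ionise the C-α–O bond; this can lower the trans/cis ratio but not the enantiopurity, because C-β is untouched and trans is favoured on reclosure.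
Fallback: separate the direction of ring closure from the deprotection. Starting from 20, Et2NH (EtOH, 40 °C) adds to the ynone to give the (E)-β-diethylamino enone F6, in which only the β-carbon is electrophilic. Milder methanolic HCl (rt to 40 °C) then removes the protecting groups, and the freed ortho hydroxyl displaces diethylamine by addition–elimination, a 6-endo closure with no 5-exo counterpart, to rejoin the route at 21.

## Further compounds

F1 | step 14 | 2-lithio-1,3,5-tris(methoxymethoxy)benzene | [Li]c1c(OCOC)cc(OCOC)cc1OCOC
F2 | step 14 | 2,4,6-tris(methoxymethoxy)benzaldehyde | COCOc1cc(OCOC)c(C=O)c(OCOC)c1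
F3 | step 14 | lithium acetylide of 16 | COCOc1c(OC)cc([C@H]2Oc3cc(C#C[Li])cc(OC)c3O[C@@H]2COC(c4ccccc4)(c4ccccc4)c4ccccc4)cc1OC
F4 | step 14 | 3-{(2R,3R)-3-[3,5-dimethoxy-4-(methoxymethoxy)phenyl]-8-methoxy-2-[(trityloxy)methyl]-2,3-dihydro-1,4-benzodioxin-6-yl}-1-[2,4,6-tris(methoxymethoxy)phenyl]prop-2-yn-1-ol (both carbinol epimers) | COCOc1c(OC)cc([C@H]2Oc3cc(C#CC(O)c4c(OCOC)cc(OCOC)cc4OCOC)cc(OC)c3O[C@@H]2COC(c5ccccc5)(c5ccccc5)c5ccccc5)cc1OC
F5 | step 8 | methyl 4-{[(1R,2R)-1-hydroxy-1-[3,5-dimethoxy-4-(methoxymethoxy)phenyl]-3-(trityloxy)propan-2-yl]oxy}-3-methoxy-5-(4,4,5,5-tetramethyl-1,3,2-dioxaborolan-2-yl)benzoate | COCOc1c(OC)cc([C@@H](O)[C@H](Oc2c(B3OC(C)(C)C(C)(C)O3)cc(C(=O)OC)cc2OC)COC(c4ccccc4)(c4ccccc4)c4ccccc4)cc1OC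
F6 | step 15 | (E)-3-(diethylamino)-3-{(2R,3R)-3-[3,5-dimethoxy-4-(methoxymethoxy)phenyl]-8-methoxy-2-[(trityloxy)methyl]-2,3-dihydro-1,4-benzodioxin-6-yl}-1-[2,4,6-tris(methoxymethoxy)phenyl]prop-2-en-1-one | COCOc1c(OC)cc([C@H]2Oc3cc(/C(=C\C(=O)c4c(OCOC)cc(OCOC)cc4OCOC)N(CC)CC)cc(OC)c3O[C@@H]2COC(c5ccccc5)(c5ccccc5)c5ccccc5)cc1OC
A1 | alternative 1 | 3-hydroxy-4-{[(2R)-1,3-dihydroxy-1-(4-hydroxy-3,5-dimethoxyphenyl)propan-2-yl]oxy}-5-methoxybenzaldehyde (either C-1 epimer) | COc1cc(C(O)[C@H](Oc2c(O)cc(C=O)cc2OC)CO)cc(OC)c1O
A2 | alternative 1 | 4-[(2S)-2-(4-formyl-2-hydroxy-6-methoxyphenoxy)-3-hydroxypropylidene]-2,6-dimethoxycyclohexa-2,5-dien-1-one (para-quinone methide) | COC1=CC(=C[C@@H](CO)Oc2c(O)cc(C=O)cc2OC)C=C(OC)C1=O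
A3 | alternative 1 | (2R,3R)-3-(4-hydroxy-3,5-dimethoxyphenyl)-2-(hydroxymethyl)-8-methoxy-2,3-dihydro-1,4-benzodioxine-6-carbaldehyde | COc1cc([C@H]2Oc3cc(C=O)cc(OC)c3O[C@@H]2CO)cc(OC)c1O
A4 | alternative 2 | ethyl 3-[(2R,3R)-3-[4-(benzyloxy)-3,5-dimethoxyphenyl]-8-methoxy-2-{[(triisopropylsilyl)oxy]methyl}-2,3-dihydro-1,4-benzodioxin-6-yl]-3-oxopropanoate | COc1cc([C@H]2Oc3cc(C(=O)CC(=O)OCC)cc(OC)c3O[C@@H]2CO[Si](C(C)C)(C(C)C)C(C)C)cc(OC)c1OCc1ccccc1
A5 | alternative 2 | aroylketene from A4, 3-[(2R,3R)-3-[4-(benzyloxy)-3,5-dimethoxyphenyl]-8-methoxy-2-{[(triisopropylsilyl)oxy]methyl}-2,3-dihydro-1,4-benzodioxin-6-yl]prop-1-ene-1,3-dione | COc1cc([C@H]2Oc3cc(C(=O)C=C=O)cc(OC)c3O[C@@H]2CO[Si](C(C)C)(C(C)C)C(C)C)cc(OC)c1OCc1ccccc1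
A6 | alternative 2 | palstatin protected as its syringyl benzyl ether and primary triisopropylsilyl ether | COc1cc([C@H]2Oc3cc(-c4cc(=O)c5c(O)cc(O)cc5o4)cc(OC)c3O[C@@H]2CO[Si](C(C)C)(C(C)C)C(C)C)cc(OC)c1OCc1ccccc1
A7 | alternative 3 | 4-fluoro-3-hydroxy-5-methoxybenzaldehyde | COc1cc(C=O)cc(O)c1F
A8 | alternative 3 | (2S,3R)-2-[3,5-dimethoxy-4-(methoxymethoxy)phenyl]-3-[(methoxymethoxy)methyl]oxirane (cis) | COCOc1c(OC)cc([C@@H]2O[C@@H]2COCOC)cc1OC
A9 | alternative 3 | (2R,3R)-3-[3,5-dimethoxy-4-(methoxymethoxy)phenyl]-8-methoxy-2-[(methoxymethoxy)methyl]-2,3-dihydro-1,4-benzodioxine-6-carbaldehyde | COc1cc([C@H]2Oc3cc(C=O)cc(OC)c3O[C@@H]2COCOC)cc(OC)c1OCOC
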